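## The problem

Rings are numbered as in orsellinic acid: the carbonyl-bearing carbon is C1, the hydrogen-bonded hydroxyl sits on C2 and the methyl on C6.

The target 18 is a tridepside of three 6-methylsalicylate rings joined head to tail by two aryl ester bonds. Ring A carries the free carboxylic acid, ring B is the central orsellinate, and ring C is a 2,4,5-trihydroxy-6-methylbenzoyl unit. There is no stereocentre, so the whole difficulty is regiochemical and chemoselective. Each ester joins a di-ortho-substituted benzoyl carbon to the C4 oxygen of the next ring, while the C2 hydroxyls, hydrogen-bonded to their own carbonyls, must stay free. The aryl esters are activated esters that hydrolyse or transacylate under base, nucleophilic catalysis or strong acid. The salicylic acid of ring A decarboxylates on heating, and ring C is a hydroxyquinol that air oxidises once its phenols are ionised. Late steps must therefore be neutral or weakly acidic, and the final deprotection a single mild operation. Ring C differs from the other rings by the C5 oxygen next to the methyl group, which has to be placed regioselectively. The feature that opens the key step is ring B: its C2–C3–C4–C5 segment, oxygenated at C2 and C4, is a 1,3-dioxygenated buta-1,3-diene with C2 at the ketene acetal level, and its C1–C6 edge, carrying carboxyl and methyl, is a but-2-ynoate, so the ring can be grown on the ester that already links it to ring A.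

## Retrosynthesis

**18 from 17.** The last cut removes four O-benzyl bonds, three ring C ethers and the ring A ester, from tridepside 17. Benzyl is chosen because hydrogenolysis is neutral and touches neither aryl ester; any hydrolytic deprotection would compete with depside cleavage. The chelated hydroxyls of rings A and B need no protection.

**17 from 10 and 15.** The ester between the ring C carbonyl and the ring B C4 oxygen is cut, giving didepside phenol 10 and ring C acid 15. Cutting the B–A ester instead would require a C–B didepside acid with a hindered, separately unmasked carboxyl. In 10 the ring B C4 hydroxyl is the only phenol not tied up in a hydrogen bond, so the coupling needs no protecting group on 10. The forward reaction must acylate that hydroxyl with a di-ortho-substituted acid without base strong enough to scramble the existing ester.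

**10 from 4 and 7 (key disconnection).** Ring B is cut at C1–C2 and C5–C6, giving aryl but-2-ynoate 4 and diene 7. Buying ring B as an orsellinic acid derivative would be the obvious neighbour. That route needs orthogonal protection of the central ring (carboxyl against C4 hydroxyl) and a second hindered aryl ester coupling. Here the B–A ester is made from an unhindered alkynoic acid, and ring B emerges with its C2 hydroxyl chelated and its C4 hydroxyl free, ready for the next acylation. The forward reaction must fix one orientation of diene against alkyne, leave both ester carbonyls alone, and aromatise by 1,4-elimination across the silyl ketal so that C2 ends as a hydroxyl.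

**4 from 2 and 3; 2 from 1.** The ynoate ester C–O bond is cut to benzyl orsellinate 2 and but-2-ynoic acid 3. The ester 2 comes from orsellinic acid 1 by carboxylate alkylation. The only demand is acylation of the C4 hydroxyl of 2 in preference to the chelated C2 hydroxyl.

**7 from 6 from 5.** Two O–Si bonds are cut in turn: diene 7 comes from silyl enol ether 6, and 6 from methyl acetoacetate 5. This is the standard double silylation and adds no strategic risk.

**15 from 14, 13 and 11.** The acid 15 is the saponification product of tribenzyl ester 14, which comes from triol ester 13. The C5–O bond of 13 is then cut back to commercial methyl orsellinate 11, where C5 is the only open position para to a phenoxide. One oxidation on an existing orsellinate is shorter than any de novo construction of ring C, at the price of a modest-yielding step.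

## Roads not taken

**Alternative 1:** Ring C is cut at C1–C2 and traced back to cyclobutenone A2. Heating A2 should open the four-membered ring, with the hydroxyl rotating outward, to a dienylketene. A 6π electrocyclisation and tautomerisation would then give hydroquinone ester A1.
- Merits: every substituent of ring C is placed by construction. The C5 oxygen comes from the carbinol carbon, C4 from the vinylogous ester and C2 from the ketene carbonyl. The step is thermal and neutral.
- Weak points: A1 is a para-hydroquinone prone to quinone formation. Its isopropyl ether and tert-butyl ester must be exchanged for hydrogenolysable groups under Lewis or protic acid before it can serve as a coupling partner. A2 itself needs an alkenylmetal addition to an unsymmetrical cyclobutenedione. Rings A and B and both hindered depside couplings remain.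
- Comparison: for ring C regiochemistry this road is better than the chosen plan, which relies on the Elbs oxidation of step 6. The chosen plan sets against it length (15 is three steps from 11) and a key step that replaces one hindered aryl ester coupling by acylation with the unhindered acid 3.

**Alternative 2:** Ring A is cut at C1–C6 and C2–C3. Acyloxypyrone A4, carrying the whole C–B acyl group, would add alkynoate A5, and decarboxylative collapse of the bridged lactone would give perbenzylated tridepside A3.
- Merits: this is the most convergent plan. A3 is one hydrogenolysis from 18, no free phenol is present in the cycloaddition, and the orientation is polarity-matched.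
- Weak points: 2-pyrones are reluctant dienes that need high temperatures. A4 is a vinylogous mixed anhydride that can pass its acyl group to any nucleophile or to its own C3. A5 is a push–pull alkyne of low dienophilicity, and its benzyl alkynyl ether rearranges thermally before such temperatures are reached. The most valuable fragment is exposed in the riskiest step.
- Comparison: this road is better in convergence and in the protection state of its product. The chosen plan sets against it a matched pair (electron-rich 7, electron-poor 4) reacting at moderate temperature, early and on cheap material.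

**Alternative 3:** Ring C is cut at C1–C6. The tetracarbonyl aryl ester A7 would fold by aldol attack of its C2 on the C7 ketone and dehydrate to tridepside A6, with ring C as the 5-benzyl ether.
- Merits: the C5 oxygen arrives with the chain, so no arene oxidation is needed. Ring C is formed on the depside ester, so its hindered coupling is avoided, and A6 is again one hydrogenolysis from 18.
- Weak points: A7 has several modes of closure. The most threatening is lactonisation of an enol onto the aryl ester, expelling the didepside phenoxide to give a pyrone. Claisen-type C-acylation and aldol attack of the terminal methyl on the C3 ketone also compete. Assembling A7 needs polyanion acylations that two aryl esters will not tolerate, and its α-benzyloxy ketone is prone to elimination.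
- Comparison: this road is as good as or better than the chosen plan in avoiding phenol oxidation and the ring C coupling. The chosen plan sets against it a ring closure with a single mode, no strong base near the depside, and precursors 4 and 7 each two steps from commercial materials.

Key step: step 5

Remark on the chemistry: silyl enol ether 6 is expected as an E/Z mixture (E drawn) and diene 7 is drawn as the (1Z) isomer; neither geometry affects the outcome, and the ketal carbon of 8 is racemic and lost on aromatisation.

## Route

Step 1
Reactants: 1 orsellinic acid (2,4-dihydroxy-6-methylbenzoic acid)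
Product: 2 benzyl 2,4-dihydroxy-6-methylbenzoate (benzyl orsellinate)
Conditions: BnBr (1.05 equiv), KHCO3, DMF, 20 °C
Reagents that add atoms: benzyl bromide, BrCc1ccccc1
Why: Carboxylate O-alkylation (SN2); hydrogencarbonate ionises only the carboxylic acid, so the phenols are not benzylated, and room temperature avoids decarboxylation.

Step 2
Reactants: 2 benzyl 2,4-dihydroxy-6-methylbenzoate; 3 but-2-ynoic acid
Product: 4 benzyl 4-(but-2-ynoyloxy)-2-hydroxy-6-methylbenzoate
Conditions: DCC, DMAP (5 mol%), CH2Cl2, 0 to 20 °C
Reagents that add atoms: none
Why: Steglich esterification, a standard route to aryl alkynoates; the C2 hydroxyl is hydrogen-bonded to the benzyl ester carbonyl and flanked by it, so only the C4 hydroxyl should be acylated, and low temperature with little DMAP limits conjugate addition to the activated ynoate.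

Step 3
Reactants: 5 methyl acetoacetate
Product: 6 methyl (2E)-3-(trimethylsilyloxy)but-2-enoate (E/Z mixture)
Conditions: Me3SiCl, Et3N, hexane, 20 °C
Reagents that add atoms: chlorotrimethylsilane, C[Si](C)(C)Cl
Why: O-silylation of the enolised β-keto ester under amine base, the standard first stage of 1,3-bis(silyloxy)diene preparation.

Step 4
Reactants: 6 methyl (2E)-3-(trimethylsilyloxy)but-2-enoate
Product: 7 (1Z)-1-methoxy-1,3-bis(trimethylsilyloxy)buta-1,3-diene
Conditions: LiN(iPr)2 (LDA, commercial solution), THF, −78 °C; Me3SiCl, −78 to 0 °C; filtration and bulb-to-bulb distillation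
Reagents that add atoms: chlorotrimethylsilane, C[Si](C)(C)Cl
Why: Kinetic γ-deprotonation of the vinylogous ester gives the dienolate, which is silylated on the ester oxygen; the moisture-sensitive diene is used directly.

Step 5
Reactants: 4 benzyl 4-(but-2-ynoyloxy)-2-hydroxy-6-methylbenzoate; 7 (1Z)-1-methoxy-1,3-bis(trimethylsilyloxy)buta-1,3-diene
Product: 10 benzyl 4-[(2,4-dihydroxy-6-methylbenzoyl)oxy]-2-hydroxy-6-methylbenzoate (rings B–A didepside), via cyclohexa-1,4-diene cycloadduct 8 (not isolated), via ring B 4-O-trimethylsilyl ether 9 (not isolated)
Conditions: 7 (3.5 equiv, in portions), PhMe, 110 °C, sealed tube; then 1 M HCl, THF, 20 °C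
Reagents that add atoms: none
Why: This is the Diels–Alder benzannulation of a 1,3-dioxygenated silyloxydiene with a 2-alkynoate, a known route to resorcylate esters, applied here to an aryl ynoate. The cycloaddition is polar and highly asynchronous: the unsubstituted CH2 terminus of 7, to which both oxygen-bearing carbons push electron density, bonds first to the methyl-bearing β-carbon of 4, and the developing allenoate closes onto the ketene acetal carbon, so that C5–C6 and C1–C2 of ring B form and the six-membered ring closes as the intermolecular (4+2) adduct 8. The silyl ketal carbon of 8 expels methoxytrimethylsilane to give a cyclohexadienone that tautomerises to phenol 9, and dilute acid then cleaves the aryl silyl ether. No stereocentre survives, since the ketal carbon of 8 is formed racemic and becomes the sp2 carbon C2. The selectivity needed is regiochemical (hydroxyl next to the ester, methyl on the other side) and is secured by this polarity match, because the reverse orientation would pair the two electron-rich termini. Chemoselectivity against the two ester carbonyls rests on the absence of a Lewis acid, without which silyl ketene acetals do not acylate esters, while the aryl ester lowers the alkyne LUMO relative to an alkyl butynoate. The excess of 7 allows for transient silylation of the chelated ring A hydroxyl and of the new ring B phenol, both reversed in the acidic work-up.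

Step 6
Reactants: 11 methyl orsellinate (methyl 2,4-dihydroxy-6-methylbenzoate)
Product: 13 methyl 2,4,5-trihydroxy-6-methylbenzoate, via C5 aryl sulfate potassium salt 12 (not isolated)
Conditions: K2S2O8, 2 M aq. NaOH, 0 to 20 °C; aq. HCl to pH 4, extract unreacted 11; then aq. HCl, 80 °C, N2
Reagents that add atoms: potassium peroxodisulfate K2S2O8, [K+].[K+].[O-]S(=O)(=O)OOS(=O)(=O)[O-]
Why: Elbs persulfate oxidation; peroxodisulfate attacks para to a phenoxide, and C5 is the only open para position (para to the C2 oxygen; the position para to the C4 oxygen is C1), giving the aryl sulfate that acid hydrolyses to the hydroquinone. The hindered methyl ester should survive cold alkali and warm dilute acid.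

Step 7
Reactants: 13 methyl 2,4,5-trihydroxy-6-methylbenzoate
Product: 14 methyl 2,4,5-tris(benzyloxy)-6-methylbenzoate
Conditions: BnBr (3.6 equiv), K2CO3, DMF, 60 °C, Ar
Reagents that add atoms: benzyl bromide, BrCc1ccccc1
Why: Williamson etherification; warming in DMF is needed to alkylate the chelated C2 hydroxyl, and exclusion of air protects the hydroxyquinol until all three phenols are capped.

Step 8
Reactants: 14 methyl 2,4,5-tris(benzyloxy)-6-methylbenzoate
Product: 15 2,4,5-tris(benzyloxy)-6-methylbenzoic acid
Conditions: KOH, DMSO–H2O, 90 °C; then aq. HCl
Reagents that add atoms: potassium hydroxide KOH (hydroxide oxygen), [K+].[OH-]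
Why: Saponification of a di-ortho-substituted methyl benzoate; poorly solvated hydroxide in aqueous DMSO is the usual remedy for such hindered esters, and benzyl ethers are inert to it.

Step 9
Reactants: 15 2,4,5-tris(benzyloxy)-6-methylbenzoic acid; 10 benzyl 4-[(2,4-dihydroxy-6-methylbenzoyl)oxy]-2-hydroxy-6-methylbenzoate
Product: 17 benzyl 4-{[4-{[2,4,5-tris(benzyloxy)-6-methylbenzoyl]oxy}-2-hydroxy-6-methylbenzoyl]oxy}-2-hydroxy-6-methylbenzoate, via mixed trifluoroacetic anhydride 16 (not isolated)
Conditions: (CF3CO)2O, PhMe, 20 °C; then 10, 20 °C; aq. NaHCO3 work-up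
Reagents that add atoms: none
Why: Mixed-anhydride esterification, the classical depside coupling; the acyl trifluoroacetate of a hindered, electron-rich benzoic acid is reactive enough to acylate a phenol without base. Only the ring B C4 hydroxyl should react because the two C2 hydroxyls are chelated, and the acidic medium avoids base-induced transacylation of the existing aryl ester.

Step 10
Reactants: 17 benzyl-protected tridepside
Product: 18 4-{[4-{[2,4,5-trihydroxy-6-methylbenzoyl]oxy}-2-hydroxy-6-methylbenzoyl]oxy}-2-hydroxy-6-methylbenzoic acid (target)
Conditions: H2 (1 atm), Pd/C, EtOAc, 20 °C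
Reagents that add atoms: none
Why: Hydrogenolysis of three benzyl ethers and one benzyl ester under neutral conditions; aryl esters are inert to it, and a non-nucleophilic solvent with work-up under inert gas protects the depside links and the hydroxyquinol ring.

## Compound list

1 | orsellinic acid (2,4-dihydroxy-6-methylbenzoic acid) | Cc1cc(O)cc(O)c1C(=O)O | starting material
2 | benzyl 2,4-dihydroxy-6-methylbenzoate | Cc1cc(O)cc(O)c1C(=O)OCc1ccccc1 | intermediate
3 | but-2-ynoic acid | CC#CC(=O)O | starting material
4 | benzyl 4-(but-2-ynoyloxy)-2-hydroxy-6-methylbenzoate | CC#CC(=O)Oc1cc(C)c(C(=O)OCc2ccccc2)c(O)c1 | intermediate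
5 | methyl acetoacetate | CC(=O)CC(=O)OC | starting material
6 | methyl (2E)-3-(trimethylsilyloxy)but-2-enoate (E/Z mixture, E drawn) | C/C(O[Si](C)(C)C)=C\C(=O)OC | intermediate
7 | (1Z)-1-methoxy-1,3-bis(trimethylsilyloxy)buta-1,3-diene | C=C(O[Si](C)(C)C)/C=C(\O[Si](C)(C)C)OC | intermediate
8 | benzyl 2-hydroxy-4-{[6-methoxy-2-methyl-4,6-bis(trimethylsilyloxy)cyclohexa-1,4-diene-1-carbonyl]oxy}-6-methylbenzoate (racemic, not isolated) | COC1(O[Si](C)(C)C)C=C(O[Si](C)(C)C)CC(C)=C1C(=O)Oc1cc(C)c(C(=O)OCc2ccccc2)c(O)c1 | intermediate
9 | benzyl 2-hydroxy-4-{[2-hydroxy-6-methyl-4-(trimethylsilyloxy)benzoyl]oxy}-6-methylbenzoate (not isolated) | Cc1cc(O[Si](C)(C)C)cc(O)c1C(=O)Oc1cc(C)c(C(=O)OCc2ccccc2)c(O)c1 | intermediate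
10 | benzyl 4-[(2,4-dihydroxy-6-methylbenzoyl)oxy]-2-hydroxy-6-methylbenzoate | Cc1cc(O)cc(O)c1C(=O)Oc1cc(C)c(C(=O)OCc2ccccc2)c(O)c1 | intermediate
11 | methyl orsellinate (methyl 2,4-dihydroxy-6-methylbenzoate) | COC(=O)c1c(C)cc(O)cc1O | starting material
12 | potassium 4,6-dihydroxy-3-(methoxycarbonyl)-2-methylphenyl sulfate (not isolated) | COC(=O)c1c(C)c(OS(=O)(=O)[O-])c(O)cc1O.[K+] | intermediate
13 | methyl 2,4,5-trihydroxy-6-methylbenzoate | COC(=O)c1c(C)c(O)c(O)cc1O | intermediate
14 | methyl 2,4,5-tris(benzyloxy)-6-methylbenzoate | COC(=O)c1c(C)c(OCc2ccccc2)c(OCc2ccccc2)cc1OCc1ccccc1 | intermediate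
15 | 2,4,5-tris(benzyloxy)-6-methylbenzoic acid | Cc1c(OCc2ccccc2)c(OCc2ccccc2)cc(OCc2ccccc2)c1C(=O)O | intermediate
16 | 2,4,5-tris(benzyloxy)-6-methylbenzoic trifluoroacetic anhydride (not isolated) | Cc1c(OCc2ccccc2)c(OCc2ccccc2)cc(OCc2ccccc2)c1C(=O)OC(=O)C(F)(F)F | intermediate
17 | benzyl 4-{[4-{[2,4,5-tris(benzyloxy)-6-methylbenzoyl]oxy}-2-hydroxy-6-methylbenzoyl]oxy}-2-hydroxy-6-methylbenzoate | Cc1cc(OC(=O)c2c(C)cc(OC(=O)c3c(OCc4ccccc4)cc(OCc4ccccc4)c(OCc4ccccc4)c3C)cc2O)cc(O)c1C(=O)OCc1ccccc1 | intermediate
18 | 4-{[4-{[2,4,5-trihydroxy-6-methylbenzoyl]oxy}-2-hydroxy-6-methylbenzoyl]oxy}-2-hydroxy-6-methylbenzoic acid | Cc1cc(OC(=O)c2c(C)cc(OC(=O)c3c(O)cc(O)c(O)c3C)cc2O)cc(O)c1C(=O)O | target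

## Step count and least certain steps

Total: 10 steps. Longest linear sequence: 5 steps (steps 1, 2, 5, 9, 10 from orsellinic acid 1; equally steps 6, 7, 8, 9, 10 from methyl orsellinate 11).

**Key step (step 5).** Three things are most likely to go wrong.
- Thermal decay of the acyclic diene (silyl migration, protodesilylation by the phenols) may outrun cycloaddition to a β-methylated, only moderately electron-poor alkyne.
- Attack of the diene on the aryl ester carbonyl would cut the depside link.
- Aromatisation by loss of silanol instead of the silyl methyl ether would leave a methyl ether on ring B C2.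

The fallback keeps the same two bonds but changes the diene and the aromatisation mode. It sets out from 4 and returns at 10. Commercial dimedone is O-silylated (Me3SiCl, Et3N) to 5,5-dimethyl-3-(trimethylsilyloxy)cyclohex-2-en-1-one F1. Deprotonation with LiN(iPr)2 and silylation give the conformationally locked, thermally robust 5,5-dimethyl-1,3-bis(trimethylsilyloxy)cyclohexa-1,3-diene F2. Heating 4 with F2 at about 140 °C should give the bicyclo[2.2.2]octadiene adduct F3, which loses 2-methylpropene by retro-Diels–Alder reaction to the ring B bis(trimethylsilyl) ether F4. Dilute acid then gives 10. No ketal is involved, so a C2 methyl ether cannot arise.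

**Step 6.** Elbs oxidations often stop at low conversion, and the hydroxyquinol product can be over-oxidised to a quinone in the alkaline medium.

The fallback introduces the C5 oxygen by formylation and oxygen insertion. It sets out from 11 and returns at 14. Dibenzylation (BnBr, K2CO3, DMF) gives methyl 2,4-bis(benzyloxy)-6-methylbenzoate F5. Vilsmeier–Haack formylation (POCl3, DMF) should go to C5, the position para to the C2 ether and less shielded than C3, giving methyl 2,4-bis(benzyloxy)-5-formyl-6-methylbenzoate F6. Baeyer–Villiger oxidation with mCPBA gives methyl 2,4-bis(benzyloxy)-5-(formyloxy)-6-methylbenzoate F7. Methanolysis (K2CO3, MeOH) gives methyl 2,4-bis(benzyloxy)-5-hydroxy-6-methylbenzoate F8, and benzylation then gives 14.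

**Step 9.** Acylation by the doubly ortho-substituted acyl donor may be slow enough for three side processes to intervene: trifluoroacetylation of the phenol, acid-induced loss of a benzyl ether from the electron-rich ring C, and acyl exchange at the existing depside ester.

The fallback uses a preformed acyl chloride under weakly basic conditions. It sets out from 15 and returns at 17. Oxalyl chloride with catalytic DMF in CH2Cl2 converts 15 into 2,4,5-tris(benzyloxy)-6-methylbenzoyl chloride F9. F9 is added to 10 and pyridine in CH2Cl2 at 0 °C without nucleophilic catalyst, relying again on the chelation of the two C2 hydroxyls.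

**Step 2.** Carbodiimide and DMAP activation of an alkynoic acid can lead to conjugate addition of the catalyst or phenol to the activated ynoate, to isomerisation towards the allenoate, and to N-acylurea formation.

The fallback avoids both carbodiimide and nucleophilic catalyst. It sets out from 3 and returns at 4. Oxalyl chloride with catalytic DMF in CH2Cl2 at 0 °C converts 3 into but-2-ynoyl chloride F10. F10 is added to 2 and 2,6-lutidine in CH2Cl2 at −20 °C; the hindered base cannot add to the triple bond.

## Further compounds

F1 | step 5 | 5,5-dimethyl-3-(trimethylsilyloxy)cyclohex-2-en-1-one | CC1(C)CC(=O)C=C(O[Si](C)(C)C)C1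
F2 | step 5 | 5,5-dimethyl-1,3-bis(trimethylsilyloxy)cyclohexa-1,3-diene | CC1(C)CC(O[Si](C)(C)C)=CC(O[Si](C)(C)C)=C1
F3 | step 5 | benzyl 2-hydroxy-6-methyl-4-{[3,8,8-trimethyl-1,5-bis(trimethylsilyloxy)bicyclo[2.2.2]octa-2,5-diene-2-carbonyl]oxy}benzoate (racemic) | O=C(Oc1cc(C)c(C(=O)OCc2ccccc2)c(O)c1)C1=C(C)C2C(O[Si](C)(C)C)=CC1(O[Si](C)(C)C)CC2(C)C
F4 | step 5 | benzyl 4-{[2,4-bis(trimethylsilyloxy)-6-methylbenzoyl]oxy}-2-hydroxy-6-methylbenzoate | Cc1cc(O[Si](C)(C)C)cc(O[Si](C)(C)C)c1C(=O)Oc1cc(C)c(C(=O)OCc2ccccc2)c(O)c1
F5 | step 6 | methyl 2,4-bis(benzyloxy)-6-methylbenzoate | COC(=O)c1c(C)cc(OCc2ccccc2)cc1OCc1ccccc1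
F6 | step 6 | methyl 2,4-bis(benzyloxy)-5-formyl-6-methylbenzoate | COC(=O)c1c(C)c(C=O)c(OCc2ccccc2)cc1OCc1ccccc1
F7 | step 6 | methyl 2,4-bis(benzyloxy)-5-(formyloxy)-6-methylbenzoate | COC(=O)c1c(C)c(OC=O)c(OCc2ccccc2)cc1OCc1ccccc1
F8 | step 6 | methyl 2,4-bis(benzyloxy)-5-hydroxy-6-methylbenzoate | COC(=O)c1c(C)c(O)c(OCc2ccccc2)cc1OCc1ccccc1
F9 | step 9 | 2,4,5-tris(benzyloxy)-6-methylbenzoyl chloride | Cc1c(OCc2ccccc2)c(OCc2ccccc2)cc(OCc2ccccc2)c1C(=O)Cl
F10 | step 2 | but-2-ynoyl chloride | CC#CC(=O)Cl
A1 | alternative 1 | tert-butyl 2,5-dihydroxy-4-isopropoxy-6-methylbenzoate | Cc1c(O)c(OC(C)C)cc(O)c1C(=O)OC(C)(C)C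
A2 | alternative 1 | tert-butyl (2E)-3-(1-hydroxy-2-isopropoxy-4-oxocyclobut-2-en-1-yl)but-2-enoate (racemic) | C/C(=C\C(=O)OC(C)(C)C)C1(O)C(OC(C)C)=CC1=O
A3 | alternative 2 | benzyl 2-(benzyloxy)-4-{[2-(benzyloxy)-4-{[2,4,5-tris(benzyloxy)-6-methylbenzoyl]oxy}-6-methylbenzoyl]oxy}-6-methylbenzoate | Cc1cc(OC(=O)c2c(C)cc(OC(=O)c3c(OCc4ccccc4)cc(OCc4ccccc4)c(OCc4ccccc4)c3C)cc2OCc2ccccc2)cc(OCc2ccccc2)c1C(=O)OCc1ccccc1
A4 | alternative 2 | 6-methyl-2-oxo-2H-pyran-4-yl 2-(benzyloxy)-4-{[2,4,5-tris(benzyloxy)-6-methylbenzoyl]oxy}-6-methylbenzoate | Cc1cc(OC(=O)c2c(C)cc(OC(=O)c3c(OCc4ccccc4)cc(OCc4ccccc4)c(OCc4ccccc4)c3C)cc2OCc2ccccc2)cc(=O)o1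
A5 | alternative 2 | benzyl 3-(benzyloxy)prop-2-ynoate | O=C(OCc1ccccc1)C#COCc1ccccc1
A6 | alternative 3 | benzyl 2-(benzyloxy)-4-{[2-(benzyloxy)-4-{[5-(benzyloxy)-2,4-dihydroxy-6-methylbenzoyl]oxy}-6-methylbenzoyl]oxy}-6-methylbenzoate | Cc1c(OCc2ccccc2)c(O)cc(O)c1C(=O)Oc1cc(C)c(C(=O)Oc2cc(C)c(C(=O)OCc3ccccc3)c(OCc3ccccc3)c2)c(OCc2ccccc2)c1
A7 | alternative 3 | 6-(benzyloxy)-3,5,7-trioxooctanoate ester of the ring B C4 hydroxyl of the benzyl-protected rings B–A didepside (racemic) | CC(=O)C(OCc1ccccc1)C(=O)CC(=O)CC(=O)Oc1cc(C)c(C(=O)Oc2cc(C)c(C(=O)OCc3ccccc3)c(OCc3ccccc3)c2)c(OCc2ccccc2)c1
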